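Retrosynthesis (azulene numbering of the target): cut the ester C–O at the CH2O group on C6; the C3=C3a double bond (back to two ketones); the C4–C5 bond of the seven-membered ring together with a new, temporary O–C7 bond (retro-Claisen); then C8a–CH3 and C8a–C1 (enolate alkylations).
Enabling feature: C6=C7 lies γ,δ to C3a (C3a–C4–C5–C6=C7). With C3a as a ketone the seven-membered ring is a cyclohept-4-enone, the Claisen product of a five-membered 2-methylidene-5-alkenyloxolane whose ring oxygen becomes the C3a carbonyl oxygen.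
Forward: oxolan-2-one 8 (its C5 is the future C7) is alkylated twice at C3 (future C8a), methylenated, and ring-expanded from the five-membered oxolane to the seven-membered cycloheptenone. A McMurry coupling then closes the five-membered carbocycle as the C3=C3a alkene; desilylation and Mitsunobu esterification finish.
Stereochemistry: an oxazaborolidine reduction sets C5 of the oxolanone. That centre steers methyl iodide to the opposite ring face to create the quaternary carbon (future C8a, R), and is then erased when it becomes sp2 in the ring expansion. The oxolane O–C bond, absent from the target, is the temporary control element.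

Key step: step 10

Remark: the branched alkenyl group is assumed to act as the large substituent in the oxazaborolidine reduction. Because C5 of the oxolane is erased in step 10, the enantiomeric purity of the target rests on the diastereomeric purity of 16, which is therefore freed of its C3 epimer before step 9.

Step 1
Reactants: 1 2-bromoprop-2-en-1-ol
Product: 2 [(2-bromoprop-2-en-1-yl)oxy](tert-butyl)diphenylsilane
Conditions: t-BuPh2SiCl, imidazole, CH2Cl2, 0 °C to rt
Reagents that add atoms: tert-butyl(chloro)diphenylsilane, CC(C)(C)[Si](Cl)(c1ccccc1)c1ccccc1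
Why: Imidazole-promoted silylation of the primary alcohol should be clean and installs an ether that withstands the organometallic, enolate, titanium and thermal steps that follow.

Step 2
Reactants: 2 [(2-bromoprop-2-en-1-yl)oxy](tert-butyl)diphenylsilane; 3 methyl 4-chloro-4-oxobutanoate
Product: 6 methyl 5-({[tert-butyl(diphenyl)silyl]oxy}methyl)-4-oxohex-5-enoate, via alkenyllithium 4 (not isolated), via alkenylzinc chloride 5 (not isolated)
Conditions: t-BuLi (2.1 equiv), Et2O, −78 °C; ZnCl2, THF, −78 to 0 °C; then 3, Pd(PPh3)4 (5 mol %), THF, 0 °C to rt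
Reagents that add atoms: none
Why: Bromine–lithium exchange, transmetalation to zinc and a palladium-catalysed Negishi acylation of the acid chloride should give the 2-substituted vinyl ketone while the methyl ester, which an organozinc does not attack, stays intact.

Step 3
Reactants: 6 methyl 5-({[tert-butyl(diphenyl)silyl]oxy}methyl)-4-oxohex-5-enoate
Product: 8 (5R)-5-(3-{[tert-butyl(diphenyl)silyl]oxy}prop-1-en-2-yl)oxolan-2-one, via hydroxy ester 7 (not isolated)
Conditions: (S)-1-methyl-3,3-diphenyltetrahydro-1H,3H-pyrrolo[1,2-c][1,3,2]oxazaborole (15 mol %), catecholborane, toluene, −78 °C; MeOH quench; then PPTS (cat.), CH2Cl2, rt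
Reagents that add atoms: none
Why: A Corey–Bakshi–Shibata reduction should deliver hydride to the ketone face fixed by the (S)-oxazaborolidine with the branched alkenyl group as the large substituent, which sets the (R)-carbinol centre, and the γ-hydroxy ester then lactonises under mild acid.

Step 4
Reactants: 9 ethyl 4-methyl-3-oxopentanoate
Product: 10 ethyl 2-[2-(propan-2-yl)-1,3-dioxolan-2-yl]acetate
Conditions: HOCH2CH2OH, p-TsOH (cat.), toluene, reflux, Dean–Stark trap
Reagents that add atoms: ethane-1,2-diol, OCCO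
Why: Acid-catalysed ketalisation with azeotropic removal of water should mask the ketone of the β-keto ester while the ester is left untouched.

Step 5
Reactants: 10 ethyl 2-[2-(propan-2-yl)-1,3-dioxolan-2-yl]acetate
Product: 11 2-[2-(propan-2-yl)-1,3-dioxolan-2-yl]ethan-1-ol
Conditions: LiAlH4, THF, 0 °C
Reagents that add atoms: none
Why: Hydride reduction of the ester to the primary alcohol should be straightforward, the dioxolane being inert to LiAlH4.

Step 6
Reactants: 11 2-[2-(propan-2-yl)-1,3-dioxolan-2-yl]ethan-1-ol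
Product: 12 2-(2-iodoethyl)-2-(propan-2-yl)-1,3-dioxolane
Conditions: I2, PPh3, imidazole, CH2Cl2, 0 °C to rt
Reagents that add atoms: iodine, II
Why: An Appel-type iodination should convert the primary alcohol into the iodide, with imidazole buffering the medium so that the ketal survives.

Step 7
Reactants: 8 (5R)-5-(3-{[tert-butyl(diphenyl)silyl]oxy}prop-1-en-2-yl)oxolan-2-one; 12 2-(2-iodoethyl)-2-(propan-2-yl)-1,3-dioxolane
Product: 14 (3S,5R)-5-(3-{[tert-butyl(diphenyl)silyl]oxy}prop-1-en-2-yl)-3-{2-[2-(propan-2-yl)-1,3-dioxolan-2-yl]ethyl}oxolan-2-one, via lithium enolate 13 (not isolated)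
Conditions: LiN(i-Pr)2 (1.05 equiv), THF, −78 °C; then 12, DMPU, −78 to −25 °C
Reagents that add atoms: none
Why: Alkylation of the lactone lithium enolate by the primary iodide should give mainly the trans product (electrophile anti to the C5 substituent), and the configuration at C3 is of no consequence because this carbon is enolised again in step 8.

Step 8
Reactants: 14 (3S,5R)-5-(3-{[tert-butyl(diphenyl)silyl]oxy}prop-1-en-2-yl)-3-{2-[2-(propan-2-yl)-1,3-dioxolan-2-yl]ethyl}oxolan-2-one
Product: 16 (3R,5R)-5-(3-{[tert-butyl(diphenyl)silyl]oxy}prop-1-en-2-yl)-3-methyl-3-{2-[2-(propan-2-yl)-1,3-dioxolan-2-yl]ethyl}oxolan-2-one, via lithium enolate 15 (not isolated)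
Conditions: LiN(i-Pr)2, THF, −78 °C; MeI, −78 to −40 °C; chromatographic removal of the C3 epimer
Reagents that add atoms: iodomethane, CI
Why: In this second enolate alkylation methyl iodide should approach the planar enolate from the face opposite the C5 alkenyl group (1,3-induction across the oxolanone, as in sequential dialkylations of γ-substituted butyrolactones), which sets the quaternary centre as (3R) with methyl trans to the alkenyl group.

Step 9
Reactants: 16 (3R,5R)-5-(3-{[tert-butyl(diphenyl)silyl]oxy}prop-1-en-2-yl)-3-methyl-3-{2-[2-(propan-2-yl)-1,3-dioxolan-2-yl]ethyl}oxolan-2-one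
Product: 17 tert-butyl{[2-((2R,4R)-4-methyl-5-methylidene-4-{2-[2-(propan-2-yl)-1,3-dioxolan-2-yl]ethyl}oxolan-2-yl)prop-2-en-1-yl]oxy}diphenylsilane
Conditions: Cp2TiMe2 (2.5 equiv), toluene, 65 °C, dark; filtration through basic alumina
Reagents that add atoms: dimethyltitanocene, C[Ti](C)(C1C=CC=C1)C1C=CC=C1
Why: Petasis methylenation should convert the lactone carbonyl into the exocyclic enol ether in the presence of ketal, silyl ether and alkene, and the quaternary neighbour prevents the new double bond from moving into the ring.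

Step 10
Reactants: 17 tert-butyl{[2-((2R,4R)-4-methyl-5-methylidene-4-{2-[2-(propan-2-yl)-1,3-dioxolan-2-yl]ethyl}oxolan-2-yl)prop-2-en-1-yl]oxy}diphenylsilane
Product: 18 (2R)-5-({[tert-butyl(diphenyl)silyl]oxy}methyl)-2-methyl-2-{2-[2-(propan-2-yl)-1,3-dioxolan-2-yl]ethyl}cyclohept-4-en-1-one
Conditions: toluene (0.02 M), Et3N (1 vol %), sealed base-washed tube, 185 °C
Reagents that add atoms: none
Why: On heating, the allyl vinyl ether array of 17 (exocyclic CH2=C–O–CH–C(=CH2), oxolane atoms numbered as in lactone 16: O1, C2, C3 quaternary, C5) should undergo a concerted Claisen [3,3]-sigmatropic shift in which the enol ether CH2 bonds to the terminal CH2 of the 2-substituted vinyl group while O1–C5 breaks, so the five-membered oxolane is enlarged by two atoms to the cyclohept-4-enone and the ring oxygen becomes the ketone oxygen. The closest known reaction type is the thermal Claisen ring expansion of 2-alkylidene-5-vinyloxolanes to cyclohept-4-enones. The seven-membered ring is closed by the sigmatropic C–C bond formation through a boat-like bicyclic transition state, the only geometry the oxolane allows, which delivers the ring alkene necessarily as the cis endocyclic isomer with the silyloxymethyl group on its fully substituted carbon. No new stereocentre is formed: C5 becomes sp2, and the quaternary C3 is a spectator whose configuration passes unchanged into C2 of 18 (the future C8a). The step needs the [3,3] path to win over isomerisation of the enol ether and over ionisation of the allylic C–O bond with 1,3-recombination; the quaternary C3 carries no hydrogen, so the exocyclic double bond cannot migrate, and the non-polar, acid-free medium disfavours ion-pair pathways.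

Step 11
Reactants: 18 (2R)-5-({[tert-butyl(diphenyl)silyl]oxy}methyl)-2-methyl-2-{2-[2-(propan-2-yl)-1,3-dioxolan-2-yl]ethyl}cyclohept-4-en-1-one
Product: 19 (2R)-5-({[tert-butyl(diphenyl)silyl]oxy}methyl)-2-methyl-2-(4-methyl-3-oxopentyl)cyclohept-4-en-1-one
Conditions: 1 M HCl, THF, rt
Reagents that add atoms: water, O
Why: Mild aqueous acid should hydrolyse the dioxolane to the isopropyl ketone without cleaving the hindered silyl ether or moving the ring alkene.

Step 12
Reactants: 19 (2R)-5-({[tert-butyl(diphenyl)silyl]oxy}methyl)-2-methyl-2-(4-methyl-3-oxopentyl)cyclohept-4-en-1-one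
Product: 20 tert-butyl{[(8aR)-8a-methyl-3-(propan-2-yl)-1,2,4,5,8,8a-hexahydroazulen-6-yl]methoxy}diphenylsilane
Conditions: TiCl3(DME)1.5, zinc–copper couple, DME, reflux; slow addition of 19 (high dilution), then reflux
Reagents that add atoms: none
Why: In this intramolecular McMurry coupling low-valent titanium should join the two ketone carbons through a titanium pinacolate and deoxygenate it on heating to the tetrasubstituted C3=C3a alkene, whose position is fixed by the two carbonyl carbons, while the quaternary centre is untouched.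

Step 13
Reactants: 20 tert-butyl{[(8aR)-8a-methyl-3-(propan-2-yl)-1,2,4,5,8,8a-hexahydroazulen-6-yl]methoxy}diphenylsilane
Product: 21 [(8aR)-8a-methyl-3-(propan-2-yl)-1,2,4,5,8,8a-hexahydroazulen-6-yl]methanol
Conditions: Bu4NF, THF, 0 °C to rt
Reagents that add atoms: none
Why: Fluoride-induced cleavage of the silyl ether should free the primary allylic alcohol under conditions that leave both alkenes alone.

Step 14
Reactants: 21 [(8aR)-8a-methyl-3-(propan-2-yl)-1,2,4,5,8,8a-hexahydroazulen-6-yl]methanol; 22 4-hydroxy-3-methoxybenzoic acid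
Product: 23 [(8aR)-8a-methyl-3-(propan-2-yl)-1,2,4,5,8,8a-hexahydroazulen-6-yl]methyl 4-hydroxy-3-methoxybenzoate
Conditions: PPh3, DIAD, THF, 0 °C to rt
Reagents that add atoms: none
Why: In this Mitsunobu esterification the carboxylic acid, far more acidic than the phenol, should be the partner that displaces the alkoxyphosphonium group at the primary allylic carbon, so the phenol needs no protection and the neutral conditions spare the diene.

Compound list
1 | 2-bromoprop-2-en-1-ol | OCC(Br)=C | starting material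
2 | [(2-bromoprop-2-en-1-yl)oxy](tert-butyl)diphenylsilane | C=C(Br)CO[Si](c1ccccc1)(c1ccccc1)C(C)(C)C | intermediate
3 | methyl 4-chloro-4-oxobutanoate | COC(=O)CCC(=O)Cl | starting material
4 | (3-{[tert-butyl(diphenyl)silyl]oxy}prop-1-en-2-yl)lithium | [Li]C(=C)CO[Si](c1ccccc1)(c1ccccc1)C(C)(C)C | intermediate
5 | (3-{[tert-butyl(diphenyl)silyl]oxy}prop-1-en-2-yl)zinc chloride | Cl[Zn]C(=C)CO[Si](c1ccccc1)(c1ccccc1)C(C)(C)C | intermediate
6 | methyl 5-({[tert-butyl(diphenyl)silyl]oxy}methyl)-4-oxohex-5-enoate | COC(=O)CCC(=O)C(=C)CO[Si](c1ccccc1)(c1ccccc1)C(C)(C)C | intermediate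
7 | methyl (4R)-5-({[tert-butyl(diphenyl)silyl]oxy}methyl)-4-hydroxyhex-5-enoate | COC(=O)CC[C@@H](O)C(=C)CO[Si](c1ccccc1)(c1ccccc1)C(C)(C)C | intermediate
8 | (5R)-5-(3-{[tert-butyl(diphenyl)silyl]oxy}prop-1-en-2-yl)oxolan-2-one | O=C1CC[C@H](C(=C)CO[Si](c2ccccc2)(c2ccccc2)C(C)(C)C)O1 | intermediate
9 | ethyl 4-methyl-3-oxopentanoate | CCOC(=O)CC(=O)C(C)C | starting material
10 | ethyl 2-[2-(propan-2-yl)-1,3-dioxolan-2-yl]acetate | CCOC(=O)CC1(C(C)C)OCCO1 | intermediate
11 | 2-[2-(propan-2-yl)-1,3-dioxolan-2-yl]ethan-1-ol | OCCC1(C(C)C)OCCO1 | intermediate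
12 | 2-(2-iodoethyl)-2-(propan-2-yl)-1,3-dioxolane | ICCC1(C(C)C)OCCO1 | intermediate
13 | lithium (5R)-5-(3-{[tert-butyl(diphenyl)silyl]oxy}prop-1-en-2-yl)-4,5-dihydrofuran-2-olate (enolate of 8) | [Li]OC1=CC[C@H](C(=C)CO[Si](c2ccccc2)(c2ccccc2)C(C)(C)C)O1 | intermediate
14 | (3S,5R)-5-(3-{[tert-butyl(diphenyl)silyl]oxy}prop-1-en-2-yl)-3-{2-[2-(propan-2-yl)-1,3-dioxolan-2-yl]ethyl}oxolan-2-one | O=C1[C@@H](CCC2(C(C)C)OCCO2)C[C@H](C(=C)CO[Si](c3ccccc3)(c3ccccc3)C(C)(C)C)O1 | intermediate
15 | lithium (5R)-5-(3-{[tert-butyl(diphenyl)silyl]oxy}prop-1-en-2-yl)-3-{2-[2-(propan-2-yl)-1,3-dioxolan-2-yl]ethyl}-4,5-dihydrofuran-2-olate (enolate of 14) | [Li]OC1=C(CCC2(C(C)C)OCCO2)C[C@H](C(=C)CO[Si](c3ccccc3)(c3ccccc3)C(C)(C)C)O1 | intermediate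
16 | (3R,5R)-5-(3-{[tert-butyl(diphenyl)silyl]oxy}prop-1-en-2-yl)-3-methyl-3-{2-[2-(propan-2-yl)-1,3-dioxolan-2-yl]ethyl}oxolan-2-one | O=C1[C@](C)(CCC2(C(C)C)OCCO2)C[C@H](C(=C)CO[Si](c3ccccc3)(c3ccccc3)C(C)(C)C)O1 | intermediate
17 | tert-butyl{[2-((2R,4R)-4-methyl-5-methylidene-4-{2-[2-(propan-2-yl)-1,3-dioxolan-2-yl]ethyl}oxolan-2-yl)prop-2-en-1-yl]oxy}diphenylsilane | C=C1[C@](C)(CCC2(C(C)C)OCCO2)C[C@H](C(=C)CO[Si](c3ccccc3)(c3ccccc3)C(C)(C)C)O1 | intermediate
18 | (2R)-5-({[tert-butyl(diphenyl)silyl]oxy}methyl)-2-methyl-2-{2-[2-(propan-2-yl)-1,3-dioxolan-2-yl]ethyl}cyclohept-4-en-1-one | O=C1CCC(CO[Si](c2ccccc2)(c2ccccc2)C(C)(C)C)=CC[C@@]1(C)CCC3(C(C)C)OCCO3 | intermediate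
19 | (2R)-5-({[tert-butyl(diphenyl)silyl]oxy}methyl)-2-methyl-2-(4-methyl-3-oxopentyl)cyclohept-4-en-1-one | O=C1CCC(CO[Si](c2ccccc2)(c2ccccc2)C(C)(C)C)=CC[C@@]1(C)CCC(=O)C(C)C | intermediate
20 | tert-butyl{[(8aR)-8a-methyl-3-(propan-2-yl)-1,2,4,5,8,8a-hexahydroazulen-6-yl]methoxy}diphenylsilane | CC(C)C1=C2CCC(CO[Si](c3ccccc3)(c3ccccc3)C(C)(C)C)=CC[C@@]2(C)CC1 | intermediate
21 | [(8aR)-8a-methyl-3-(propan-2-yl)-1,2,4,5,8,8a-hexahydroazulen-6-yl]methanol | CC(C)C1=C2CCC(CO)=CC[C@@]2(C)CC1 | intermediate
22 | 4-hydroxy-3-methoxybenzoic acid | COc1cc(C(=O)O)ccc1O | starting material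
23 | [(8aR)-8a-methyl-3-(propan-2-yl)-1,2,4,5,8,8a-hexahydroazulen-6-yl]methyl 4-hydroxy-3-methoxybenzoate | COc1cc(C(=O)OCC2=CC[C@@]3(C)CCC(C(C)C)=C3CC2)ccc1O | target

Total step count: 14. Longest linear sequence: 11 steps (steps 1–3 and 7–14; steps 4–6 prepare iodide 12).

Steps most likely to fail

Step 12. The coupling may stop at the pinacol stage because both carbinol carbons are crowded, and electron transfer from low-valent titanium to the allylic silyloxymethyl unit may cleave its C–O bond reductively. The fallback sets out from 19 and comes back at 20 by separating C–C bond formation from deoxygenation. SmI2 in THF should effect the intramolecular pinacol coupling to the cis-diol (8aR)-6-({[tert-butyl(diphenyl)silyl]oxy}methyl)-8a-methyl-3-(propan-2-yl)-1,2,3,3a,4,5,8,8a-octahydroazulene-3,3a-diol F1. Thiophosgene and DMAP should convert it into the cyclic 3,3a-thiocarbonate F2, and heating F2 with P(OMe)3 (Corey–Winter olefination) should extrude carbon dioxide and sulfur to give 20.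

Step 8. Facial selectivity may be poor because methyl iodide is a small electrophile and the directing group sits two ring atoms away; any C3 epimer carried forward becomes the enantiomer after step 10. The fallback sets out from 6 and comes back at 18. It reverses the order of the two alkylations in the enantiomeric lactone series, so that the bulky iodide 12, not methyl iodide, makes the quaternary centre under the influence of C5. Reduction of 6 with the (R)-configured oxazaborolidine and catecholborane should give methyl (4S)-5-({[tert-butyl(diphenyl)silyl]oxy}methyl)-4-hydroxyhex-5-enoate F3, which lactonises to (5S)-5-(3-{[tert-butyl(diphenyl)silyl]oxy}prop-1-en-2-yl)oxolan-2-one F4. Methylation (LiN(i-Pr)2, MeI) should give (3R,5S)-5-(3-{[tert-butyl(diphenyl)silyl]oxy}prop-1-en-2-yl)-3-methyloxolan-2-one F5. Renewed enolisation and alkylation with 12 anti to the C5 group should give (3R,5S)-5-(3-{[tert-butyl(diphenyl)silyl]oxy}prop-1-en-2-yl)-3-methyl-3-{2-[2-(propan-2-yl)-1,3-dioxolan-2-yl]ethyl}oxolan-2-one F6, the C5 epimer of 16. Petasis methylenation should give tert-butyl{[2-((2S,4R)-4-methyl-5-methylidene-4-{2-[2-(propan-2-yl)-1,3-dioxolan-2-yl]ethyl}oxolan-2-yl)prop-2-en-1-yl]oxy}diphenylsilane F7. The Claisen ring expansion of F7, which erases C5, converges on 18.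

Step 7. Substitution at the unactivated iodide may be slow, so that elimination from 12 and self-condensation of the lactone enolate compete. The fallback sets out from 8 and comes back at 14. It attaches the chain by conjugate addition instead of substitution: enolate 13 is added at −78 °C to 4-methylpent-1-en-3-one to give (3S,5R)-5-(3-{[tert-butyl(diphenyl)silyl]oxy}prop-1-en-2-yl)-3-(4-methyl-3-oxopentyl)oxolan-2-one F8. Ketalisation of the side-chain ketone with ethane-1,2-diol (PPTS, benzene, Dean–Stark trap) then gives 14.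

Further compounds
F1 | step 12 | (8aR)-6-({[tert-butyl(diphenyl)silyl]oxy}methyl)-8a-methyl-3-(propan-2-yl)-1,2,3,3a,4,5,8,8a-octahydroazulene-3,3a-diol (cis-diol) | CC(C)C1(O)CC[C@]2(C)CC=C(CO[Si](c3ccccc3)(c3ccccc3)C(C)(C)C)CCC12O
F2 | step 12 | cyclic 3,3a-thiocarbonate of F1 | CC(C)C12CC[C@]3(C)CC=C(CO[Si](c4ccccc4)(c4ccccc4)C(C)(C)C)CCC13OC(=S)O2
F3 | step 8 | methyl (4S)-5-({[tert-butyl(diphenyl)silyl]oxy}methyl)-4-hydroxyhex-5-enoate | COC(=O)CC[C@H](O)C(=C)CO[Si](c1ccccc1)(c1ccccc1)C(C)(C)C
F4 | step 8 | (5S)-5-(3-{[tert-butyl(diphenyl)silyl]oxy}prop-1-en-2-yl)oxolan-2-one | O=C1CC[C@@H](C(=C)CO[Si](c2ccccc2)(c2ccccc2)C(C)(C)C)O1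
F5 | step 8 | (3R,5S)-5-(3-{[tert-butyl(diphenyl)silyl]oxy}prop-1-en-2-yl)-3-methyloxolan-2-one | O=C1[C@H](C)C[C@@H](C(=C)CO[Si](c2ccccc2)(c2ccccc2)C(C)(C)C)O1
F6 | step 8 | (3R,5S)-5-(3-{[tert-butyl(diphenyl)silyl]oxy}prop-1-en-2-yl)-3-methyl-3-{2-[2-(propan-2-yl)-1,3-dioxolan-2-yl]ethyl}oxolan-2-one | O=C1[C@](C)(CCC2(C(C)C)OCCO2)C[C@@H](C(=C)CO[Si](c3ccccc3)(c3ccccc3)C(C)(C)C)O1
F7 | step 8 | tert-butyl{[2-((2S,4R)-4-methyl-5-methylidene-4-{2-[2-(propan-2-yl)-1,3-dioxolan-2-yl]ethyl}oxolan-2-yl)prop-2-en-1-yl]oxy}diphenylsilane | C=C1[C@](C)(CCC2(C(C)C)OCCO2)C[C@@H](C(=C)CO[Si](c3ccccc3)(c3ccccc3)C(C)(C)C)O1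
F8 | step 7 | (3S,5R)-5-(3-{[tert-butyl(diphenyl)silyl]oxy}prop-1-en-2-yl)-3-(4-methyl-3-oxopentyl)oxolan-2-one | O=C1[C@@H](CCC(=O)C(C)C)C[C@H](C(=C)CO[Si](c2ccccc2)(c2ccccc2)C(C)(C)C)O1
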